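Lay the two earlier runs side by side at equal times.

| setting | north | east | alpha | epsilon | eta |
|---|---|---|---|---|---|
| substrate | 0.086 M | 0.22 M | 0.080 M | 0.15 M | 0.30 M |
| remark | run made earlier | run made earlier |  |  |  |
| time |  |  | 8.0 h | 8.0 h | 8.0 h |

| north: time / h | north: target / % | east: time / h | east: target / % |
|---|---|---|---|
| 0.667 | 25.7 | 0.667 | 25.6 |
| 2.00 | 48.5 | 1.33 | 40.0 |
| 4.00 | 54.3 | 2.50 | 51.1 |
| 6.00 | 50.3 | 4.00 | 53.9 |
| 8.00 | 46.7 | 8.00 | 44.6 |

(scatter of a reading: 0.5 percentage points)

- a species is counted by the substrate in it: one self-condensation product or side product counts as two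
- steps thought possible: substrate <-> other conformer; substrate -> target; other conformer -> isomer of the product A; other conformer <-> third conformer; third conformer -> third product; target <-> isomer of the product B; 2 other conformer -> self-condensation product; substrate + target -> side product
- "hardly changes" means that all values lie within two and a half points (for a concentration: within two and a half percent of the largest)

1. amount of target at the end, in percent of the substrate charged for alpha, epsilon, eta, in this order
2. how the row runs (falls, then rises / hardly changes / rises, then falls / falls all the way / rises all the way)

I draw the north run first. It holds 25.7 % at 0.667 h, then gains 23 percentage points in twice that time, so the climb is already bending. The next 2.00 h add 5.8 points, which puts the knee near 54.3 % at 4.00 h. After that the curve loses 7.6 points by 8.00 h and reaches no level within the readings. The east run, with 2.56 times the charge, reads 25.6 % at 0.667 h and 53.9 % at 4.00 h, each within 0.71 points of the north run at that time.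

A curve in percent made by first-order steps does not move with the charge, while a step with two partners does move it. I therefore measure the second-order part directly. At 4.00 h the gap between the runs gives 0.0299 M⁻¹, the charge slope: the fraction of the charge lost as target per molar of extra charge.

I take this gap and not the one at 8.00 h, which reads 2.1 points. Both steps with two partners need an early form of the charge, and once the target stops rising I expect their gap to stand, not widen. Each gap carries a scatter of 0.71 points.

Centring on the mean end reading, 45.6 % at 0.153 M, I commit to 45.9 %, 45.7 % and 45.2 %. The spread is 0.66 points, with a scatter of 1.2 points, against the margin of 2.5 points, so I say the row hardly changes.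

The forecast gives 46.8 %, 45.7 % and 43.4 % and calls the row falls all the way, in its words “a steady fall is likelier”.

The flask gives 46.2 %, 45.9 % and 45.4 %: hardly changes.

    substrate ⇌ other conformer (K = 7.40, k = 4.30 × 10⁻⁵ s⁻¹)
    substrate → target (k = 1.40 × 10⁻⁴ s⁻¹)
    other conformer → isomer of the product A (k = 2.80 × 10⁻⁴ s⁻¹)
    other conformer ⇌ third conformer (K = 4.70, k = 2.10 × 10⁻⁵ s⁻¹)
    third conformer → third product (k = 1.40 × 10⁻⁴ s⁻¹)
    target ⇌ isomer of the product B (K = 1.00, k = 3.40 × 10⁻⁵ s⁻¹)
    2 other conformer → self-condensation product (k = 5.80 × 10⁻⁵ M⁻¹ s⁻¹)
    substrate + target → side product (k = 2.00 × 10⁻⁵ M⁻¹ s⁻¹)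

The main loss is first order: the path from target to isomer of the product B. Taking it away in eta lifts the target from 45.4 % to 74.3 %, and in alpha from 46.2 % to 75.9 %, so it costs 29 points at the high charge and 30 points at the low one. Carried from alpha's value, the charge slope gives 45.5 % for eta, which stands at 45.4 %. For epsilon it gives 46.0 %, and epsilon stands at 45.9 %.

(The runs are simulated with made-up constants, noise included.)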